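**Retrosynthetic overview**
1. Rings: A = methoxylated ring, B = para-phenylene ring, C = hydroxylated ring, D = meta-phenylene ring; the target is the 20-membered ring A–O–B–CH2CH2–C–O–D–CH2CH2–A.
2. Last disconnection: the CH2–CH2 bond between the benzylic carbons on ring B and ring C. It is made as a C=C by Ramberg–Bäcklund ring contraction of a 21-membered benzylic sulfone (ring B–CH2–SO2–CH2–ring C), which forms the C–C bond, contracts the ring and expels sulfur as SO2 in one operation. One hydrogenation then gives the bridge and frees the ring C phenol.
3. Enabling feature: both carbons of that bond are benzylic CH2 groups (on C-1 of ring B and C-1 of ring C, each para to a diaryl ether oxygen). A bridging SO2 is therefore doubly activated for α-halogenation and 1,3-elimination, and the one-atom-larger sulfide ring closes by simple double S-alkylation.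
4. Sulfone ← sulfide ← seco dibromide ← seco diol ← aldehyde ester; the latter comes from two SNAr diaryl ether formations flanking a Wittig/hydrogenation that builds the ring D–CH2CH2–ring A bibenzyl.
5. Ring order: the four benzene rings are bought; the 21-membered thia-macrocycle is closed first (step 9) and then contracted to the 20-membered ring of the target (step 11).

Key step: step 11

Assumptions: compounds 4 and 9 are taken as commercial. The alkene geometry of the two stilbene intermediates (7 and 18) does not matter because both are hydrogenated; the Z isomers are drawn and E/Z mixtures are acceptable.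

**Route**

Step 1
Reactants: 1 isovanillin (3-hydroxy-4-methoxybenzaldehyde); 2 ethyl 4-fluorobenzoate
Product: 3 ethyl 4-(5-formyl-2-methoxyphenoxy)benzoate
Conditions: K2CO3, DMF, 130 °C
Reagents that add atoms: none
Why: Nucleophilic aromatic substitution (SNAr) in which the phenoxide of 1 displaces the fluoride para to the ester of 2 through a Meisenheimer adduct, while the non-enolisable aldehyde and the ethyl ester should tolerate anhydrous carbonate.

Step 2
Reactants: 4 3-(benzyloxy)benzyl bromide
Product: 5 [3-(benzyloxy)benzyl]triphenylphosphonium bromide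
Conditions: PPh3, toluene, reflux
Reagents that add atoms: triphenylphosphine, c1ccc(cc1)P(c1ccccc1)c1ccccc1
Why: SN2 quaternisation of the phosphine by a benzylic bromide, the standard preparation of a Wittig salt, which should crystallise from the hot toluene.

Step 3
Reactants: 3 ethyl 4-(5-formyl-2-methoxyphenoxy)benzoate; 5 [3-(benzyloxy)benzyl]triphenylphosphonium bromide
Product: 7 ethyl 4-{5-[2-(3-benzyloxyphenyl)ethenyl]-2-methoxyphenoxy}benzoate (Z drawn; E/Z mixture expected), via phosphonium ylide 6 (not isolated)
Conditions: K2CO3, 18-crown-6 (cat.), CH2Cl2, reflux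
Reagents that add atoms: none
Why: Wittig olefination in which the semi-stabilised ylide 6, formed by solid–liquid phase-transfer deprotonation, condenses with the aldehyde of 3 while the ester is untouched, and no geometric control is needed because step 4 saturates the alkene.

Step 4
Reactants: 7 ethyl 4-{5-[2-(3-benzyloxyphenyl)ethenyl]-2-methoxyphenoxy}benzoate
Product: 8 ethyl 4-{5-[2-(3-hydroxyphenyl)ethyl]-2-methoxyphenoxy}benzoate
Conditions: H2 (1 atm), 10% Pd/C, EtOAc/EtOH, rt
Reagents that add atoms: none
Why: Heterogeneous catalytic hydrogenation saturates the stilbene and hydrogenolyses the benzyl ether in the same operation, releasing the ring D phenol, while the ester, the diaryl ether and the methyl ether are inert.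

Step 5
Reactants: 9 4-fluoro-3-hydroxybenzaldehyde
Product: 10 3-(benzyloxy)-4-fluorobenzaldehyde
Conditions: BnBr, K2CO3, acetone, reflux
Reagents that add atoms: benzyl bromide, BrCc1ccccc1
Why: Williamson ether synthesis on the phenoxide, with benzyl chosen because the last hydrogenation of the route removes it.

Step 6
Reactants: 8 ethyl 4-{5-[2-(3-hydroxyphenyl)ethyl]-2-methoxyphenoxy}benzoate; 10 3-(benzyloxy)-4-fluorobenzaldehyde
Product: 11 ethyl 4-[5-(2-{3-[2-(benzyloxy)-4-formylphenoxy]phenyl}ethyl)-2-methoxyphenoxy]benzoate
Conditions: K2CO3, DMF, 130 °C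
Reagents that add atoms: none
Why: SNAr of the ring D phenoxide at the fluoride para to the aldehyde of 10, a known reactivity pattern of 3-alkoxy-4-fluorobenzaldehydes, with the ethyl ester stable to anhydrous carbonate.

Step 7
Reactants: 11 ethyl 4-[5-(2-{3-[2-(benzyloxy)-4-formylphenoxy]phenyl}ethyl)-2-methoxyphenoxy]benzoate
Product: 12 seco diol {3-(benzyloxy)-4-[3-(2-{3-[4-(hydroxymethyl)phenoxy]-4-methoxyphenyl}ethyl)phenoxy]phenyl}methanol
Conditions: LiAlH4, THF, 0 °C to rt
Reagents that add atoms: none
Why: Hydride reduction converts the ethyl ester on ring B and the aldehyde on ring C into the two benzylic alcohols in one step, with all ethers inert.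

Step 8
Reactants: 12 seco diol
Product: 13 seco dibromide 2-(benzyloxy)-4-(bromomethyl)-1-[3-(2-{3-[4-(bromomethyl)phenoxy]-4-methoxyphenyl}ethyl)phenoxy]benzene
Conditions: PBr3, CH2Cl2, 0 °C
Reagents that add atoms: phosphorus tribromide, BrP(Br)Br
Why: Conversion of benzylic alcohols into bromides through their phosphite esters (SN2 by bromide), under which aryl, methyl and benzyl ethers should be stable at 0 °C.

Step 9
Reactants: 13 seco dibromide
Product: 14 macrocyclic sulfide (21-membered ring; ring B–CH2–S–CH2–ring C; ring C carries OBn)
Conditions: Na2S·9H2O, EtOH/THF, slow addition of 13 (high dilution), 50 °C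
Reagents that add atoms: sodium sulfide (used as the nonahydrate), [Na+].[Na+].[S-2]
Why: Double SN2 thioetherification as in standard thiacyclophane synthesis, in which the first alkylation gives a tethered benzylic thiolate whose intramolecular attack on the second benzylic bromide should be favoured under dilution.

Step 10
Reactants: 14 macrocyclic sulfide
Product: 15 macrocyclic sulfone (21-membered ring; ring B–CH2–SO2–CH2–ring C; ring C carries OBn)
Conditions: mCPBA (2.2 equiv), CH2Cl2, 0 °C to rt
Reagents that add atoms: 3-chloroperbenzoic acid, OOC(=O)c1cccc(Cl)c1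
Why: Electrophilic oxidation of the sulfide through the sulfoxide to the sulfone, with no alkene, carbonyl or free phenol present to compete.

Step 11
Reactants: 15 macrocyclic sulfone
Product: 18 O-benzyl macrocyclic stilbene (20-membered ring; ring B–CH=CH–ring C; Z drawn), via α-bromo sulfone 16 (not isolated), via episulfone 17 (not isolated)
Conditions: CBr2F2, KOH/Al2O3, t-BuOH/CH2Cl2, 0 °C to rt
Reagents that add atoms: none
Why: Ramberg–Bäcklund reaction with in situ halogenation: KOH on alumina deprotonates one of the two benzylic α-sulfonyl CH2 groups and CBr2F2 brominates the carbanion to give 16, deprotonation of the other benzylic α-carbon then displaces bromide intramolecularly (1,3-elimination), which forms the bond between the benzylic carbons of ring B and ring C, and the thiirane 1,1-dioxide 17 extrudes SO2 to leave stilbene 18. The closest known reaction type is exactly this Meyers–Chan variant, established for dibenzyl sulfones (stilbenes) and for the ring contraction of cyclic benzylic sulfones to cyclophane-type alkenes. The bond-forming ring closure is a 3-exo-tet cyclisation to the episulfone, and loss of SO2 converts the 21-membered thia ring into the 20-membered ring of the target. The stereocentres of 16 and 17 are transient and none remains; the alkene geometry follows from the cis or trans episulfone that the macrocycle can accommodate (Z expected) and is erased in step 12. The step needs site selectivity for the two CH2SO2 carbons and mono-bromination: only these positions are acidic enough for KOH (the CH2CH2 bridge and the OCH2Ph group are not), bromination at either of them converges on the same episulfone, and the fast 1,3-elimination of a benzylic α-bromo sulfone should outrun a second bromination. Because the bond is made inside a ring that already exists, the closure is unimolecular and needs no high dilution.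

Step 12
Reactants: 18 O-benzyl macrocyclic stilbene
Product: 19 pakyonol
Conditions: H2 (1 atm), 10% Pd/C, EtOAc/MeOH, rt
Reagents that add atoms: none
Why: Catalytic hydrogenation reduces the stilbene C=C of either geometry to the CH2–CH2 bridge and hydrogenolyses the benzyl ether to the ring C phenol, and the target has no stereocentre to set.

**Compound list**

1 | isovanillin (3-hydroxy-4-methoxybenzaldehyde) | COc1ccc(C=O)cc1O | starting material
2 | ethyl 4-fluorobenzoate | CCOC(=O)c1ccc(F)cc1 | starting material
3 | ethyl 4-(5-formyl-2-methoxyphenoxy)benzoate | CCOC(=O)c1ccc(Oc2cc(C=O)ccc2OC)cc1 | intermediate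
4 | 3-(benzyloxy)benzyl bromide | BrCc1cccc(OCc2ccccc2)c1 | starting material
5 | [3-(benzyloxy)benzyl]triphenylphosphonium bromide | [Br-].c1ccc(cc1)[P+](Cc1cccc(OCc2ccccc2)c1)(c1ccccc1)c1ccccc1 | intermediate
6 | [3-(benzyloxy)benzylidene]triphenylphosphorane (ylide, not isolated) | c1ccc(cc1)P(=Cc1cccc(OCc2ccccc2)c1)(c1ccccc1)c1ccccc1 | intermediate
7 | ethyl 4-{5-[(Z)-2-(3-benzyloxyphenyl)ethenyl]-2-methoxyphenoxy}benzoate (Z drawn; E/Z mixture expected) | CCOC(=O)c1ccc(Oc2cc(/C=C\c3cccc(OCc4ccccc4)c3)ccc2OC)cc1 | intermediate
8 | ethyl 4-{5-[2-(3-hydroxyphenyl)ethyl]-2-methoxyphenoxy}benzoate | CCOC(=O)c1ccc(Oc2cc(CCc3cccc(O)c3)ccc2OC)cc1 | intermediate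
9 | 4-fluoro-3-hydroxybenzaldehyde | O=Cc1ccc(F)c(O)c1 | starting material
10 | 3-(benzyloxy)-4-fluorobenzaldehyde | O=Cc1ccc(F)c(OCc2ccccc2)c1 | intermediate
11 | ethyl 4-[5-(2-{3-[2-(benzyloxy)-4-formylphenoxy]phenyl}ethyl)-2-methoxyphenoxy]benzoate | CCOC(=O)c1ccc(Oc2cc(CCc3cccc(Oc4ccc(C=O)cc4OCc5ccccc5)c3)ccc2OC)cc1 | intermediate
12 | seco diol {3-(benzyloxy)-4-[3-(2-{3-[4-(hydroxymethyl)phenoxy]-4-methoxyphenyl}ethyl)phenoxy]phenyl}methanol | OCc1ccc(Oc2cc(CCc3cccc(Oc4ccc(CO)cc4OCc5ccccc5)c3)ccc2OC)cc1 | intermediate
13 | seco dibromide 2-(benzyloxy)-4-(bromomethyl)-1-[3-(2-{3-[4-(bromomethyl)phenoxy]-4-methoxyphenyl}ethyl)phenoxy]benzene | BrCc1ccc(Oc2cc(CCc3cccc(Oc4ccc(CBr)cc4OCc5ccccc5)c3)ccc2OC)cc1 | intermediate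
14 | macrocyclic sulfide (21-membered; the benzylic CH2 of ring B and that of ring C joined through one sulfur; OBn on ring C) | COc1ccc2cc1Oc1ccc(cc1)CSCc1ccc(c(OCc3ccccc3)c1)Oc1cccc(c1)CC2 | intermediate
15 | macrocyclic sulfone (S,S-dioxide of 14) | COc1ccc2cc1Oc1ccc(cc1)CS(=O)(=O)Cc1ccc(c(OCc3ccccc3)c1)Oc1cccc(c1)CC2 | intermediate
16 | α-bromo sulfone (Br on the benzylic carbon next to ring B; racemic; the regioisomer brominated next to ring C converges; not isolated) | COc1ccc2cc1Oc1ccc(cc1)C(Br)S(=O)(=O)Cc1ccc(c(OCc3ccccc3)c1)Oc1cccc(c1)CC2 | intermediate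
17 | episulfone (cis-2,3-diaryl thiirane 1,1-dioxide fused in the macrocycle; relative configuration, racemic; not isolated) | COc1ccc2cc1Oc1ccc(cc1)[C@H]1[C@H](S1(=O)=O)c1ccc(c(OCc3ccccc3)c1)Oc1cccc(c1)CC2 | intermediate
18 | O-benzyl macrocyclic stilbene (20-membered; ring B–CH=CH–ring C; Z drawn, E isomer equally usable) | COc1ccc2cc1Oc1ccc(cc1)/C=C\c1ccc(c(OCc3ccccc3)c1)Oc1cccc(c1)CC2 | intermediate
19 | pakyonol | COc1ccc2cc1Oc1ccc(cc1)CCc1ccc(c(O)c1)Oc1cccc(c1)CC2 | target

**Step count and risks**

Total step count: 12. Longest linear sequence: 10 steps (steps 1, 3, 4, 6, 7, 8, 9, 10, 11, 12, from isovanillin 1).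

Steps most likely to fail:

Step 11 (ring contraction). A second bromination of the α-bromo sulfone, or a slow 1,3-elimination because the contraction builds strain around the para,para-linked stilbene, could divert material to halogenated by-products. The fallback sets out from seco diol 12. Oxidation with MnO2 (CH2Cl2, rt) should give the seco dialdehyde F1. An intramolecular McMurry coupling of F1 (TiCl4, Zn, pyridine, THF, reflux, slow addition) should then close the same carbon–carbon bond as the alkene. The route is rejoined at stilbene 18.

Step 9 (thia-macrocyclisation). Intermolecular S-alkylation may outrun ring closure and give oligomers, or the activated benzylic bromides may solvolyse in the protic medium before sulfur arrives. The fallback sets out from seco dibromide 13. An intramolecular Wurtz-type reductive coupling (Na, tetraphenylethylene, THF, −40 °C to rt, high dilution), a known way to close bis(bibenzyl) macrocycles at a benzylic CH2–CH2 bond, should give O-benzylpakyonol F2 directly. Hydrogenolysis of F2 (H2, 10% Pd/C, EtOAc, rt) then comes back to the route at the target 19.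

Step 1 (first diaryl ether). Fluoride displacement on a ring activated only by an ester may be sluggish, so that at the temperature needed the phenoxide attacks the ester (transesterification or dealkylation) instead of the ring. The fallback sets out from isovanillin 1. Chan–Lam coupling with commercial 4-(ethoxycarbonyl)phenylboronic acid (Cu(OAc)2, pyridine, 4 Å molecular sieves, CH2Cl2, air, rt) should form the same C–O bond by oxidative copper-mediated arylation. It comes back to the route directly at 3, and no new compound is made (F0).

**Further compounds**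

F1 | step 11 | seco dialdehyde 3-(benzyloxy)-4-(3-{2-[3-(4-formylphenoxy)-4-methoxyphenyl]ethyl}phenoxy)benzaldehyde | O=Cc1ccc(Oc2cc(CCc3cccc(Oc4ccc(C=O)cc4OCc5ccccc5)c3)ccc2OC)cc1
F2 | step 9 | O-benzylpakyonol | COc1ccc2cc1Oc1ccc(cc1)CCc1ccc(c(OCc3ccccc3)c1)Oc1cccc(c1)CC2
F0 | step 1 | none | none
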